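- Count the half-lives of D in grey and ochre before touching the next charge: if the half-life stretches in these runs, plan on the charge of Q, not on waiting.

| setting | grey | ochre | flask |
|---|---|---|---|
| D | 20 mM | 20 mM | 20 mM |
| Q | 40 mM | 40 mM | 40.0 mM |
| E | 0.27 mM | 0.60 mM | 0.400 mM |
| remark | run made earlier | run made earlier |  |
| time |  |  | 2.5 min |
| volume of the second phase over the first |  |  | 1.0 |

| run | time / s | G / % | D / % |
|---|---|---|---|
| grey | 10.0 | 8 | 94 |
| grey | 15.0 | 9 | 90 |
| grey | 20.0 | 11 | 86 |
| grey | 30.0 | 21 | 81 |
| grey | 50.0 | 24 | 74 |
| grey | 80.0 | 30 | 66 |
| grey | 120 | 41 | 60 |
| ochre | 10.0 | 6 | 94 |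
| ochre | 20.0 | 17 | 90 |
| ochre | 30.0 | 16 | 85 |
| ochre | 50.0 | 26 | 74 |
| ochre | 80.0 | 33 | 63 |
| ochre | 90.0 | 38 | 62 |
| ochre | 120 | 39 | 56 |

(readings scatter by 2 percentage points)

- the G standing at 2.5 min, as a percentage of the D charged
- the change that raises the amount of G at 2.5 min, in percent of the D charged most ("none" if none brings more than 2 percentage points) (eta / gamma / none)
- amount of G at 2.5 min, in percent of the D charged, after eta

- eta: doubling the transfer coefficient of Q, all else as stated
- gamma: doubling the amount of Q, all else as stated

- in the second phase: Q; everything else is in the first
- charges count per volume of the first phase; a concentration in a rate is the amount of a species over the volume of its own phase; every rate counts per litre of the first phase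
- the numbers in the tables scatter with a standard deviation of 2 percentage points
- the earlier runs hold the two phases in the same ratio of volumes as the flask asked about

- Pool grey and ochre: their E charges differ by a factor 2.22, yet D reads 74% in both at 50.0 s, and 60% against 56% at 120 s.
- Read the pooled D over the first 50.0 s: its half-life is 1.92 min.
- Then read 3.32 min for the late half-life of D, the time D would need to halve at the pace it keeps between 50.0 s and 120 s. That is longer than the first value, so the half-life is stretching.
- Carry my own reckoning to the flask: from the pooled 58.0% of D at 120 s, decay at the pace of the late half-life gives D 52.2% at 2.5 min, so G 47.8%. I expect this estimate to run high, since the half-life read in the runs was stretching. So plan to change the charge of the next run, not its time.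
- The forecast says G 46%, best change gamma, and 55% after eta, lower than my G on the first point. Its ground for the choice: “Doubling Q raises the driving force whether control is by transfer or by chemistry”.
- The flask gives G 43.8%, below both figures. The best change is gamma, which gains 20 percentage points against 5.5 points for eta, and eta brings 49.3%, not 55%.

    Z ⇌ Q, rate k1*([Z] - [Q]/K1) per volume of the first phase (partition coefficient = 0.560, kL = 0.00436 /s)
    D + Z ⇌ G (K = 53.8 /M, k = 33.5 /M/s)
    Z + E → J (k = 65.9 /M/s)

- On this flask the half-life of D from 1.25 min to 2.50 min is 4.97 min, longer than 3.32 min. It stretches mainly because G falls back to D + Z. With that falling back taken away, the same flask stands at >99.9% of G instead of 43.8%; as it is, the backward turnover of the passing of D + Z into G is 98% of its forward one.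
- Take the neighbour flask, the same charge read at 1.0 min, which lies inside the window where 3.32 min was read. From the pooled 74% of D at 50.0 s, the late half-life gives G 28.5%; the computed neighbour flask holds G 29.2%.

Readings and results were computed for an exercise; the scatter is artificial.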